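**Plan**

- Lactone numbering: O1, C2 (C=O), C3 (carbinol carrying the arylmethyl group), C4, C5; C6 is the side-chain carbinol carbon. The enabling feature is the α-hydroxy acyl pair C2/C3 inside the γ-lactone ring, which is the rearranged form of a hemiketal carbon (C2) next to a ketone (C3) in a 2-hydroxy-2-arylmethyl-furan-3-one.
- Retrosynthesis cuts C3–CH2Ar and O1–C2 together (arylmethyl back to C2, ring opened) to an acyclic 5-hydroxy-2,3-diketone. The diketone goes back to a C2≡C3 alkyne, which is cut at C4–C6 (allenylstannane + O-silyl vanillin), at C3–C4 (acetylide + Weinreb amide) and at the benzylic carbon–C2 bond (benzylic bromide + ethynyl Grignard).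
- Forward, the chain is joined linearly in the reverse order of these cuts. The alkyne is then raised to the diketone via the Z-alkene and the diol, the C5 hydroxyl is released, and the lactone (the only ring made) closes in the rearrangement; fluoride removes the silyl groups.
- Stereochemistry: the propargylic carbinol (future C4) comes from a catalyst-controlled transfer hydrogenation and is relayed by anti SN2' stannylation and anti SE2' addition. C6 comes from the syn-selective open transition state of that addition. C3 is set by the C4 substituent, which sends the migrating arylmethyl group to the opposite ring face.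

Key step: step 15

Abbreviations: Ar = 3-methoxy-4-[(triisopropylsilyl)oxy]phenyl; TBS = tert-butyldimethylsilyl; TIPS = triisopropylsilyl. Atom labels O1, C2–C6 of the lactone are used for all intermediates.
Assumption: Weinreb amide 7 is taken as a catalogue reagent.
Assumption: the ring–chain tautomers 19 and 20 are handled as one material, drawn and counted as open-chain 19.

**Route**

Step 1
Reactants: 1 vanillin
Product: 2 3-methoxy-4-[(triisopropylsilyl)oxy]benzaldehyde
Conditions: TIPSCl, imidazole, DMF, rt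
Reagents that add atoms: chlorotriisopropylsilane, CC(C)[Si](Cl)(C(C)C)C(C)C
Why: Silyl ether formation on a phenol is routine, and the bulky aryl TIPS ether should outlast the hydride, organometallic, Lewis-acid and HF·pyridine steps that follow yet still fall to fluoride at the end.

Step 2
Reactants: 2 3-methoxy-4-[(triisopropylsilyl)oxy]benzaldehyde
Product: 3 {3-methoxy-4-[(triisopropylsilyl)oxy]phenyl}methanol
Conditions: NaBH4, MeOH/THF, 0 °C
Reagents that add atoms: none
Why: Borohydride reduction of an aromatic aldehyde to the benzylic alcohol is chemoselective and should leave the aryl silyl ether untouched.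

Step 3
Reactants: 3 {3-methoxy-4-[(triisopropylsilyl)oxy]phenyl}methanol
Product: 4 [4-(bromomethyl)-2-methoxyphenoxy]triisopropylsilane
Conditions: PBr3, Et2O, 0 °C
Reagents that add atoms: phosphorus tribromide, BrP(Br)Br
Why: Nucleophilic substitution of an electron-rich benzylic alcohol via its phosphite ester is fast at 0 °C, and the bromide is carried on without storage.

Step 4
Reactants: 4 [4-(bromomethyl)-2-methoxyphenoxy]triisopropylsilane; 5 ethynylmagnesium bromide
Product: 6 [2-methoxy-4-(prop-2-yn-1-yl)phenoxy]triisopropylsilane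
Conditions: 5 (excess), CuCl (5 mol%), THF, 0 → 45 °C
Reagents that add atoms: none
Why: Copper-catalysed cross-coupling of an alkynyl Grignard reagent with a benzylic bromide is the standard entry to 3-arylprop-1-ynes, and the excess of 5 should suppress double benzylation.

Step 5
Reactants: 6 [2-methoxy-4-(prop-2-yn-1-yl)phenoxy]triisopropylsilane; 7 2-[(tert-butyldimethylsilyl)oxy]-N-methoxy-N-methylacetamide
Product: 10 1-[(TBS)oxy]-5-Ar-pent-3-yn-2-one, via lithium acetylide 8 (not isolated), via tetrahedral lithium adduct 9 (not isolated)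
Conditions: n-BuLi, THF, −78 °C; then 7, −78 → −30 °C; cold 1 M HCl quench
Reagents that add atoms: none
Why: Weinreb ketone synthesis: the terminal C–H is the most acidic site of 6, the chelated adduct 9 resists over-addition, and the cold acidic quench should release the ynone without base-induced propargyl–allenyl isomerisation.

Step 6
Reactants: 10 1-[(TBS)oxy]-5-Ar-pent-3-yn-2-one
Product: 11 (2R)-1-[(TBS)oxy]-5-Ar-pent-3-yn-2-ol
Conditions: Ru[(S,S)-TsDPEN](p-cymene) (1 mol%), i-PrOH, rt
Reagents that add atoms: none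
Why: Noyori asymmetric transfer hydrogenation of an ynone, in which the alkynyl group takes the place of the aryl group in the CH/π-controlled transition state, so the (S,S) catalyst should deliver hydride to the face that gives the (R)-carbinol under base-free conditions.

Step 7
Reactants: 11 (2R)-1-[(TBS)oxy]-5-Ar-pent-3-yn-2-ol
Product: 12 (2R)-1-[(TBS)oxy]-5-Ar-pent-3-yn-2-yl methanesulfonate
Conditions: MsCl, Et3N, CH2Cl2, −78 °C
Reagents that add atoms: methanesulfonyl chloride, CS(=O)(=O)Cl
Why: Sulfonylation of a secondary propargylic alcohol does not touch the C–O bond, so the configuration is retained, and the mesylate is used crude.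

Step 8
Reactants: 12 (2R)-1-[(TBS)oxy]-5-Ar-pent-3-yn-2-yl methanesulfonate
Product: 13 tributyl[(aR)-5-[(TBS)oxy]-1-Ar-penta-2,3-dien-2-yl]stannane
Conditions: Bu3SnH, LDA, THF, 0 °C; CuBr·SMe2, −78 °C; then 12, −78 °C
Reagents that add atoms: tributyltin hydride, CCCC[SnH](CCCC)CCCC
Why: Anti SN2' substitution of a propargylic mesylate by a stannylcuprate is a known centre-to-axis chirality transfer, so the (R)-mesylate should give the (aR) allene with tin on the face opposite the departing mesylate.

Step 9
Reactants: 13 tributyl[(aR)-5-[(TBS)oxy]-1-Ar-penta-2,3-dien-2-yl]stannane; 2 3-methoxy-4-[(triisopropylsilyl)oxy]benzaldehyde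
Product: 14 (1R,2R)-2-{[(TBS)oxy]methyl}-1,5-di-Ar-pent-3-yn-1-ol
Conditions: BF3·OEt2, CH2Cl2, −78 °C
Reagents that add atoms: none
Why: Lewis-acid-promoted SE2' addition of a chiral allenylstannane to an aldehyde: attack anti to tin transfers the axial chirality to the future C4, and the open transition state that turns the aldehyde aryl group away from the CH2OTBS-bearing allene terminus should give the syn carbinol at the future C6.

Step 10
Reactants: 14 (1R,2R)-2-{[(TBS)oxy]methyl}-1,5-di-Ar-pent-3-yn-1-ol
Product: 15 (1R,2R)-1-[(TBS)oxy]-2-{[(TBS)oxy]methyl}-1,5-di-Ar-pent-3-yne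
Conditions: TBSOTf, 2,6-lutidine, CH2Cl2, −78 → 0 °C
Reagents that add atoms: tert-butyldimethylsilyl trifluoromethanesulfonate, CC(C)(C)[Si](C)(C)OS(=O)(=O)C(F)(F)F
Why: Silyl triflate/lutidine silylation should cap the hindered benzylic alcohol without ionising it, and it keeps this oxygen from competing with the C5 hydroxyl for the ketone in step 15.

Step 11
Reactants: 15 (1R,2R)-1-[(TBS)oxy]-2-{[(TBS)oxy]methyl}-1,5-di-Ar-pent-3-yne
Product: 16 (1R,2R,3Z)-1-[(TBS)oxy]-2-{[(TBS)oxy]methyl}-1,5-di-Ar-pent-3-ene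
Conditions: H2 (1 atm), Pd/CaCO3 poisoned with Pb(OAc)2, quinoline, EtOAc, rt
Reagents that add atoms: none
Why: Lindlar semihydrogenation adds hydrogen syn to the alkyne and should stop at the Z-alkene without touching benzylic C–O bonds or silyl ethers.

Step 12
Reactants: 16 (1R,2R,3Z)-1-[(TBS)oxy]-2-{[(TBS)oxy]methyl}-1,5-di-Ar-pent-3-ene
Product: 17 (4S,5R)-5-[(TBS)oxy]-4-{[(TBS)oxy]methyl}-1,5-di-Ar-pentane-2,3-diol
Conditions: K2OsO4·2H2O (2 mol%), NMO, acetone/H2O, rt
Reagents that add atoms: N-methylmorpholine N-oxide, C[N+]1([O-])CCOCC1; water, O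
Why: Upjohn dihydroxylation of a 1,2-disubstituted alkene tolerates silyl ethers and electron-rich arenes, and the facial mixture at the two new carbinols does not matter because both are oxidised in the next step.

Step 13
Reactants: 17 (4S,5R)-5-[(TBS)oxy]-4-{[(TBS)oxy]methyl}-1,5-di-Ar-pentane-2,3-diol
Product: 18 (4R,5R)-5-[(TBS)oxy]-4-{[(TBS)oxy]methyl}-1,5-di-Ar-pentane-2,3-dione
Conditions: IBX, DMSO, rt
Reagents that add atoms: none
Why: IBX oxidation of a 1,2-diol gives the 1,2-diketone without glycol C–C cleavage and under neutral conditions, which should spare the base-sensitive C4–H and the β-silyloxy group.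

Step 14
Reactants: 18 (4R,5R)-5-[(TBS)oxy]-4-{[(TBS)oxy]methyl}-1,5-di-Ar-pentane-2,3-dione
Product: 19 (4R,5R)-5-[(TBS)oxy]-4-(hydroxymethyl)-1,5-di-Ar-pentane-2,3-dione
Conditions: HF·pyridine, pyridine, THF, 0 °C
Reagents that add atoms: none
Why: Buffered HF·pyridine desilylation should remove the primary alkyl TBS ether well before the hindered benzylic TBS ether and the acid-stable aryl TIPS ethers, in a medium too weakly basic to enolise C4.

Step 15
Reactants: 19 (4R,5R)-5-[(TBS)oxy]-4-(hydroxymethyl)-1,5-di-Ar-pentane-2,3-dione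
Product: 21 (3S,4R)-4-{(R)-[(TBS)oxy](Ar)methyl}-3-(Ar-methyl)-3-hydroxydihydrofuran-2(3H)-one, via cyclic hemiketal 20 (not isolated)
Conditions: Zn(OTf)2 (20 mol%), toluene, 50 °C
Reagents that add atoms: none
Why: Proposed new method: the C5 hydroxyl of 19 adds reversibly to the C2 ketone to give the 2-hydroxy-furan-3-one 20 (O1–C2 bond, 5-exo-trig; attack at C3 would need a four-membered ring), and Zn(OTf)2, bound between the C3 carbonyl oxygen and the hemiketal hydroxyl, should trigger a suprafacial 1,2-shift of the arylmethyl group from C2 to C3 while the hemiketal C–O becomes the lactone carbonyl, the ring oxygen lone pair stabilising the migration origin. The closest known reaction types are the α-ketol (acyloin) rearrangement of α-hydroxy ketones under Lewis acid or mild base and the benzilic ester rearrangement, in which an alkoxide adduct of a 1,2-diketone undergoes the same shift; what has not been shown is a cyclic hemiketal as migration origin with a benzylic migrating group. Exchanging a ketone and a hemiketal for a lactone and a tertiary alcohol makes the shift downhill and irreversible. The new stereocentre C3 is controlled by C4: the two C2 epimers of 20 interconvert through 19, and the epimer whose arylmethyl group lies trans to the bulky C4 side chain should migrate across the open ring face, placing the arylmethyl group trans and the hydroxyl cis to that side chain (3S). Chemoselectivity is needed against β-elimination of the C6 silyloxy group, epimerisation at C4 and dehydration of 20, and it rests on the absence of base, on the silyl cap at C6–O that leaves only the C5 hydroxyl able to form a hemiketal, and on arylmethyl being the only carbon substituent at C2.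

Step 16
Reactants: 21 (3S,4R)-4-{(R)-[(TBS)oxy](Ar)methyl}-3-(Ar-methyl)-3-hydroxydihydrofuran-2(3H)-one
Product: 22 (3S,4R)-3-hydroxy-4-[(R)-hydroxy(4-hydroxy-3-methoxyphenyl)methyl]-3-[(4-hydroxy-3-methoxyphenyl)methyl]dihydrofuran-2(3H)-one
Conditions: TBAF, AcOH, THF, 0 °C → rt
Reagents that add atoms: none
Why: Fluoride desilylation buffered with acetic acid should cleave the two aryl TIPS ethers and the secondary TBS ether near neutrality, which guards against translactonisation onto the freed C6 hydroxyl and against quinone methide formation from the p-hydroxybenzylic alcohol.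

**Compound list**

1 | vanillin (4-hydroxy-3-methoxybenzaldehyde) | COc1cc(C=O)ccc1O | starting material
2 | 3-methoxy-4-[(triisopropylsilyl)oxy]benzaldehyde | COc1cc(C=O)ccc1O[Si](C(C)C)(C(C)C)C(C)C | intermediate
3 | {3-methoxy-4-[(triisopropylsilyl)oxy]phenyl}methanol | COc1cc(CO)ccc1O[Si](C(C)C)(C(C)C)C(C)C | intermediate
4 | [4-(bromomethyl)-2-methoxyphenoxy]triisopropylsilane | COc1cc(CBr)ccc1O[Si](C(C)C)(C(C)C)C(C)C | intermediate
5 | ethynylmagnesium bromide | C#C[Mg]Br | starting material
6 | [2-methoxy-4-(prop-2-yn-1-yl)phenoxy]triisopropylsilane | COc1cc(CC#C)ccc1O[Si](C(C)C)(C(C)C)C(C)C | intermediate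
7 | 2-[(tert-butyldimethylsilyl)oxy]-N-methoxy-N-methylacetamide | CON(C)C(=O)CO[Si](C)(C)C(C)(C)C | starting material
8 | lithium acetylide of 6 (3-Ar-prop-1-yn-1-yllithium) | COc1cc(CC#C[Li])ccc1O[Si](C(C)C)(C(C)C)C(C)C | intermediate
9 | tetrahedral lithium adduct, lithium 1-[(TBS)oxy]-2-[methoxy(methyl)amino]-5-Ar-pent-3-yn-2-olate | COc1cc(CC#CC(O[Li])(CO[Si](C)(C)C(C)(C)C)N(C)OC)ccc1O[Si](C(C)C)(C(C)C)C(C)C | intermediate
10 | 1-[(TBS)oxy]-5-Ar-pent-3-yn-2-one | COc1cc(CC#CC(=O)CO[Si](C)(C)C(C)(C)C)ccc1O[Si](C(C)C)(C(C)C)C(C)C | intermediate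
11 | (2R)-1-[(TBS)oxy]-5-Ar-pent-3-yn-2-ol | COc1cc(CC#C[C@H](CO[Si](C)(C)C(C)(C)C)O)ccc1O[Si](C(C)C)(C(C)C)C(C)C | intermediate
12 | (2R)-1-[(TBS)oxy]-5-Ar-pent-3-yn-2-yl methanesulfonate | COc1cc(CC#C[C@H](CO[Si](C)(C)C(C)(C)C)OS(C)(=O)=O)ccc1O[Si](C(C)C)(C(C)C)C(C)C | intermediate
13 | tributyl[(aR)-5-[(TBS)oxy]-1-Ar-penta-2,3-dien-2-yl]stannane, the (M) allene | CCCC[Sn](CCCC)(CCCC)C(Cc1ccc(O[Si](C(C)C)(C(C)C)C(C)C)c(OC)c1)=[C@]=C([H])CO[Si](C)(C)C(C)(C)C | intermediate
14 | (1R,2R)-2-{[(TBS)oxy]methyl}-1,5-di-Ar-pent-3-yn-1-ol (syn) | COc1cc(CC#C[C@H](CO[Si](C)(C)C(C)(C)C)[C@@H](O)c2ccc(O[Si](C(C)C)(C(C)C)C(C)C)c(OC)c2)ccc1O[Si](C(C)C)(C(C)C)C(C)C | intermediate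
15 | (1R,2R)-1-[(TBS)oxy]-2-{[(TBS)oxy]methyl}-1,5-di-Ar-pent-3-yne | COc1cc(CC#C[C@H](CO[Si](C)(C)C(C)(C)C)[C@@H](O[Si](C)(C)C(C)(C)C)c2ccc(O[Si](C(C)C)(C(C)C)C(C)C)c(OC)c2)ccc1O[Si](C(C)C)(C(C)C)C(C)C | intermediate
16 | (1R,2R,3Z)-1-[(TBS)oxy]-2-{[(TBS)oxy]methyl}-1,5-di-Ar-pent-3-ene | COc1cc(C/C=C\[C@H](CO[Si](C)(C)C(C)(C)C)[C@@H](O[Si](C)(C)C(C)(C)C)c2ccc(O[Si](C(C)C)(C(C)C)C(C)C)c(OC)c2)ccc1O[Si](C(C)C)(C(C)C)C(C)C | intermediate
17 | (4S,5R)-5-[(TBS)oxy]-4-{[(TBS)oxy]methyl}-1,5-di-Ar-pentane-2,3-diol, mixture at C2 and C3 (the C4 letter changes by priority only) | COc1cc(CC(O)C(O)[C@H](CO[Si](C)(C)C(C)(C)C)[C@@H](O[Si](C)(C)C(C)(C)C)c2ccc(O[Si](C(C)C)(C(C)C)C(C)C)c(OC)c2)ccc1O[Si](C(C)C)(C(C)C)C(C)C | intermediate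
18 | (4R,5R)-5-[(TBS)oxy]-4-{[(TBS)oxy]methyl}-1,5-di-Ar-pentane-2,3-dione | COc1cc(CC(=O)C(=O)[C@H](CO[Si](C)(C)C(C)(C)C)[C@@H](O[Si](C)(C)C(C)(C)C)c2ccc(O[Si](C(C)C)(C(C)C)C(C)C)c(OC)c2)ccc1O[Si](C(C)C)(C(C)C)C(C)C | intermediate
19 | (4R,5R)-5-[(TBS)oxy]-4-(hydroxymethyl)-1,5-di-Ar-pentane-2,3-dione | COc1cc(CC(=O)C(=O)[C@H](CO)[C@@H](O[Si](C)(C)C(C)(C)C)c2ccc(O[Si](C(C)C)(C(C)C)C(C)C)c(OC)c2)ccc1O[Si](C(C)C)(C(C)C)C(C)C | intermediate
20 | (4R)-4-{(R)-[(TBS)oxy](Ar)methyl}-2-(Ar-methyl)-2-hydroxydihydrofuran-3(2H)-one, both C2 epimers | COc1cc(CC2(O)OC[C@H]([C@@H](O[Si](C)(C)C(C)(C)C)c3ccc(O[Si](C(C)C)(C(C)C)C(C)C)c(OC)c3)C2=O)ccc1O[Si](C(C)C)(C(C)C)C(C)C | intermediate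
21 | (3S,4R)-4-{(R)-[(TBS)oxy](Ar)methyl}-3-(Ar-methyl)-3-hydroxydihydrofuran-2(3H)-one | COc1cc(C[C@@]2(O)C(=O)OC[C@@H]2[C@@H](O[Si](C)(C)C(C)(C)C)c2ccc(O[Si](C(C)C)(C(C)C)C(C)C)c(OC)c2)ccc1O[Si](C(C)C)(C(C)C)C(C)C | intermediate
22 | (3S,4R)-3-hydroxy-4-[(R)-hydroxy(4-hydroxy-3-methoxyphenyl)methyl]-3-[(4-hydroxy-3-methoxyphenyl)methyl]dihydrofuran-2(3H)-one | COc1cc(C[C@@]2(O)C(=O)OC[C@@H]2[C@@H](O)c2ccc(O)c(OC)c2)ccc1O | target

**Step count**

Total steps: 16. Longest linear sequence: 16 (1 → 22; aldehyde 2 re-enters at step 9).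

**Steps most likely to fail**

Step 15. The hemiketal may dehydrate, the C6 silyloxy group may be lost by β-elimination after enolisation at C4, or the shift may take place on the wrong ring face. The fallback sets out from diketone 18, whose C5 oxygen is still silylated. A classical hydroxide-induced benzilic acid rearrangement (LiOH, THF/H2O, 0 °C, then mild acidification) should give the same carbon skeleton whichever carbonyl is attacked. The product is the α-hydroxy acid (3R,4R)-4-[(TBS)oxy]-3-{[(TBS)oxy]methyl}-2-hydroxy-2-(Ar-methyl)-4-Ar-butanoic acid F1, expected as both epimers at the new carbinol because no ring directs the shift. HF·pyridine in THF/pyridine then frees the primary hydroxyl, which should lactonise onto the acid. Chromatographic separation of the C3 epimers brings the route back at 21.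

Step 9. Facial selectivity at the aldehyde carbonyl may be poor for an aromatic aldehyde, so that syn and anti carbinols form together, and BF3 may ionise the electron-rich benzylic alkoxide. The fallback sets out from 14 as obtained (mixed at C6). Buffered Dess–Martin oxidation (NaHCO3, CH2Cl2, 0 °C) should give the aryl ketone (2R)-2-{[(TBS)oxy]methyl}-1,5-di-Ar-pent-3-yn-1-one F2 without touching C4. A Corey–Bakshi–Shibata reduction with (S)-2-methyl-CBS-oxazaborolidine and catecholborane at low temperature, with the aryl group as the large substituent, should then set C6 under reagent control and return single-isomer 14.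

Step 6. The skipped ynone may isomerise to the conjugated allenyl ketone under the basic amido-ruthenium catalyst, or hydride delivery may be less face-selective than expected for this α-silyloxy ketone. The fallback sets out from alkyne 6 and bypasses the ynone. A catalytic enantioselective alkynylation of commercial (tert-butyldimethylsilyloxy)acetaldehyde (Me2Zn, the chiral bis(diphenylprolinol)phenol ligand ProPhenol in the antipode that gives the (R)-carbinol, toluene, slow aldehyde addition) should form the C3–C4 bond and the stereocentre in one operation. This returns the route at 11; no new compound arises (F0).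

**Further compounds**

F1 | step 15 | (3R,4R)-4-[(TBS)oxy]-3-{[(TBS)oxy]methyl}-2-hydroxy-2-(Ar-methyl)-4-Ar-butanoic acid, both C2 epimers | COc1cc(CC(O)(C(=O)O)[C@H](CO[Si](C)(C)C(C)(C)C)[C@@H](O[Si](C)(C)C(C)(C)C)c2ccc(O[Si](C(C)C)(C(C)C)C(C)C)c(OC)c2)ccc1O[Si](C(C)C)(C(C)C)C(C)C
F2 | step 9 | (2R)-2-{[(TBS)oxy]methyl}-1,5-di-Ar-pent-3-yn-1-one | COc1cc(CC#C[C@H](CO[Si](C)(C)C(C)(C)C)C(=O)c2ccc(O[Si](C(C)C)(C(C)C)C(C)C)c(OC)c2)ccc1O[Si](C(C)C)(C(C)C)C(C)C
F0 | step 6 | none | none
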